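Both quinone rings are traced back to 5-alkyl-2-methylresorcinol units joined by a C14 chain. In ring A (methoxy-hydroxy-quinone) and ring B (dihydroxy-quinone) the two ring carbons beside the chain-bearing carbon, one C–OH and one C=O in each ring, carry oxygen and sit ortho or para to a resorcinol oxygen; all four of these C–O bonds are made in one operation by a fourfold Dakin oxidation. Its precursor is tetra-aldehyde 19, a bis-resorcinol with one methyl ether, formylated at every free ring position. The lone methyl ether is fixed by joining two differently protected rings in two Wittig steps and a thiolate mono-demethylation; air finally delivers both para-quinones.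

Key step: step 11

Assumption: 3,5-dimethoxy-4-methylbenzaldehyde (9) is taken as a catalogue chemical; the Z geometry drawn for the Wittig products is the expected major one and is of no consequence, because step 8 saturates both double bonds.

Step 1
Reactants: 1 3,5-dihydroxy-4-methylbenzoic acid; 2 benzyl bromide
Product: 3 benzyl 3,5-bis(benzyloxy)-4-methylbenzoate
Conditions: BnBr (3.5 equiv), K2CO3, DMF, 60 °C
Reagents that add atoms: benzyl bromide, BrCc1ccccc1
Why: Williamson ether synthesis combined with carboxylate alkylation, in which K2CO3 ionises both phenols and the acid and each anion displaces bromide from benzyl bromide, so exhaustive benzylation should give a single product.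

Step 2
Reactants: 3 benzyl 3,5-bis(benzyloxy)-4-methylbenzoate
Product: 4 [3,5-bis(benzyloxy)-4-methylphenyl]methanol
Conditions: LiAlH4, THF, 0 °C to rt; aqueous NaOH work-up
Reagents that add atoms: none
Why: LiAlH4 reduction of a benzoate ester to the benzylic alcohol, under which aryl benzyl ethers are inert.

Step 3
Reactants: 4 [3,5-bis(benzyloxy)-4-methylphenyl]methanol
Product: 5 3,5-bis(benzyloxy)-4-methylbenzaldehyde
Conditions: activated MnO2 (excess), CH2Cl2, rt
Reagents that add atoms: none
Why: MnO2 oxidation of a benzylic alcohol, which stops at the aldehyde and leaves the benzyl ethers untouched.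

Step 4
Reactants: 6 1,12-dibromododecane; 7 triphenylphosphine
Product: 8 (12-bromododecyl)triphenylphosphonium bromide
Conditions: 6 (4 equiv), PPh3 (1 equiv), toluene, reflux; salt triturated with Et2O/hexane, excess 6 recovered
Reagents that add atoms: triphenylphosphine, c1ccc(cc1)P(c1ccccc1)c1ccccc1
Why: SN2 quaternisation of triphenylphosphine (phosphonium salt formation), in which a fourfold excess of the dibromide keeps the second substitution minor and the salt is freed from the excess by its insolubility in ether/hexane.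

Step 5
Reactants: 8 (12-bromododecyl)triphenylphosphonium bromide; 9 3,5-dimethoxy-4-methylbenzaldehyde
Product: 11 5-[(1Z)-13-bromotridec-1-en-1-yl]-1,3-dimethoxy-2-methylbenzene, via bromoalkyl ylide 10 (not isolated)
Conditions: KN(SiMe3)2 (0.98 equiv), THF, −78 °C, 20 min; then 9, −78 °C to rt
Reagents that add atoms: none
Why: Wittig olefination with a non-stabilised ylide, generated cold with a slight deficit of base and trapped at once by the aryl aldehyde so that carbonyl addition outruns alkylation of the ylide by the remote primary bromide, the Z alkene being expected to predominate.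

Step 6
Reactants: 11 5-[(1Z)-13-bromotridec-1-en-1-yl]-1,3-dimethoxy-2-methylbenzene; 7 triphenylphosphine
Product: 12 [(12Z)-13-(3,5-dimethoxy-4-methylphenyl)tridec-12-en-1-yl]triphenylphosphonium bromide
Conditions: PPh3 (1.3 equiv), MeCN, reflux
Reagents that add atoms: triphenylphosphine, c1ccc(cc1)P(c1ccccc1)c1ccccc1
Why: SN2 phosphonium salt formation at the primary bromide, towards which the styrenic double bond and the aryl methyl ethers are unreactive.

Step 7
Reactants: 12 [(12Z)-13-(3,5-dimethoxy-4-methylphenyl)tridec-12-en-1-yl]triphenylphosphonium bromide; 5 3,5-bis(benzyloxy)-4-methylbenzaldehyde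
Product: 14 1,3-bis(benzyloxy)-5-[(1Z,13Z)-14-(3,5-dimethoxy-4-methylphenyl)tetradeca-1,13-dien-1-yl]-2-methylbenzene, via arylalkenyl ylide 13 (not isolated)
Conditions: KN(SiMe3)2 (1.0 equiv), THF, −78 °C; then 5, −78 °C to rt
Reagents that add atoms: none
Why: second Wittig olefination, which couples the dimethoxy ring (ring A) to the dibenzyloxy ring (ring B) and completes the C14 tether with the two rings carrying orthogonal ether sets.

Step 8
Reactants: 14 1,3-bis(benzyloxy)-5-[(1Z,13Z)-14-(3,5-dimethoxy-4-methylphenyl)tetradeca-1,13-dien-1-yl]-2-methylbenzene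
Product: 15 5-[14-(3,5-dimethoxy-4-methylphenyl)tetradecyl]-2-methylbenzene-1,3-diol
Conditions: H2 (1 atm), 10% Pd/C, EtOAc/EtOH, rt
Reagents that add atoms: none
Why: catalytic hydrogenation over Pd/C saturates both styrenic double bonds of either geometry and hydrogenolyses both benzyl ethers while aryl methyl ethers are stable, so ring B should emerge as the free resorcinol and ring A as its dimethyl ether.

Step 9
Reactants: 15 5-[14-(3,5-dimethoxy-4-methylphenyl)tetradecyl]-2-methylbenzene-1,3-diol
Product: 16 5-[14-(3-hydroxy-5-methoxy-4-methylphenyl)tetradecyl]-2-methylbenzene-1,3-diol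
Conditions: NaSEt (6 equiv), DMF, 140 °C, N2; then 1 M HCl
Reagents that add atoms: none
Why: thiolate SN2 O-demethylation of an aryl methyl ether, in which loss of one methyl group turns ring A into a phenoxide whose charge suppresses attack on the second methoxy group, while ring B is only a spectator bis-phenoxide, so exactly one methyl ether should remain.

Step 10
Reactants: 16 5-[14-(3-hydroxy-5-methoxy-4-methylphenyl)tetradecyl]-2-methylbenzene-1,3-diol; 17 hexamethylenetetramine
Product: 19 2-[14-(2,6-diformyl-3,5-dihydroxy-4-methylphenyl)tetradecyl]-6-hydroxy-4-methoxy-5-methylbenzene-1,3-dicarbaldehyde, via tetra-aldimine 18 (not isolated)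
Conditions: hexamethylenetetramine (10 equiv), CF3CO2H, reflux, N2; then 3 M aq HCl, 60 °C
Reagents that add atoms: hexamethylenetetramine, C1N2CN3CN1CN(C2)C3; water, O
Why: Duff formylation, in which iminium ions from the protonated cage substitute each of the four free ring positions (all ortho or para to a ring oxygen, the positions between the oxygens being blocked by methyl), hydride transfer gives the aldimines and aqueous acid hydrolyses them, the same exhaustive mode that turns phloroglucinol into its triformyl derivative.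

Step 11
Reactants: 19 2-[14-(2,6-diformyl-3,5-dihydroxy-4-methylphenyl)tetradecyl]-6-hydroxy-4-methoxy-5-methylbenzene-1,3-dicarbaldehyde
Product: 21 3-[14-(2,3,5,6-tetrahydroxy-4-methylphenyl)tetradecyl]-5-methoxy-6-methylbenzene-1,2,4-triol, via tetraformate 20 (not isolated)
Conditions: 30% aq H2O2 (4.2 equiv), B(OH)3 (8 equiv), cat. H2SO4, degassed THF, 0 °C to rt, Ar; then degassed 1 M HCl; extraction under Ar, crude used at once
Reagents that add atoms: hydrogen peroxide, OO
Why: Hydroperoxide, activated by B(OH)3, adds to each formyl carbon and the adduct rearranges by shift of the electron-rich aryl carbon from carbon to oxygen, giving the aryl formates of 20, which hydrolyse in the same flask to phenols and formic acid. The closest known reaction type is the H2O2/boric acid Dakin oxidation of ortho- and para-hydroxybenzaldehydes to catechols and hydroquinones, here required four times on one substrate. No ring is closed and no stereocentre is created; four aryl C–O bonds form at the carbons flanking the chain. The selectivity needed is aryl over hydride migration at every formyl group, and the substrate secures it: in ring A one aldehyde is ortho and the other para to the free hydroxyl, and in ring B each aldehyde is ortho to one hydroxyl and para to the other. Since every formyl group is to be converted, no site has to be chosen; survival of the electron-rich polyphenols is addressed by near-stoichiometric peroxide, an acidic medium, low temperature, exclusion of air and borate complexation of the emerging 1,2-diols. Oxidation that sets in only after all four migrations would be harmless, because step 12 takes the product to the quinones in any case.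

Step 12
Reactants: 21 3-[14-(2,3,5,6-tetrahydroxy-4-methylphenyl)tetradecyl]-5-methoxy-6-methylbenzene-1,2,4-triol
Product: 22 2-[14-(2,5-dihydroxy-4-methyl-3,6-dioxocyclohexa-1,4-dien-1-yl)tetradecyl]-3-hydroxy-6-methoxy-5-methylcyclohexa-2,5-diene-1,4-dione (CNP0130251.0)
Conditions: air, EtOAc/aq phosphate buffer (pH 7), rt, vigorous stirring; then dilute HCl wash
Reagents that add atoms: none
Why: autoxidation of a hydroxyhydroquinone (ring A) and a 1,2,4,5-tetrahydroxybenzene (ring B) to para-quinones, where ring A can form a para-quinone only across its two para hydroxyls, which keeps the methoxy group and the hydroxyl beside the chain, and ring B gives a 2,5-dihydroxy-1,4-benzoquinone whose two tautomers are identical by symmetry.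

Compound list
1 | 3,5-dihydroxy-4-methylbenzoic acid | Cc1c(O)cc(C(=O)O)cc1O | starting material
2 | benzyl bromide | BrCc1ccccc1 | starting material
3 | benzyl 3,5-bis(benzyloxy)-4-methylbenzoate | Cc1c(OCc2ccccc2)cc(C(=O)OCc2ccccc2)cc1OCc1ccccc1 | intermediate
4 | [3,5-bis(benzyloxy)-4-methylphenyl]methanol | Cc1c(OCc2ccccc2)cc(CO)cc1OCc1ccccc1 | intermediate
5 | 3,5-bis(benzyloxy)-4-methylbenzaldehyde | Cc1c(OCc2ccccc2)cc(C=O)cc1OCc1ccccc1 | intermediate
6 | 1,12-dibromododecane | BrCCCCCCCCCCCCBr | starting material
7 | triphenylphosphine | c1ccc(cc1)P(c1ccccc1)c1ccccc1 | starting material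
8 | (12-bromododecyl)triphenylphosphonium bromide | BrCCCCCCCCCCCC[P+](c1ccccc1)(c1ccccc1)c1ccccc1.[Br-] | intermediate
9 | 3,5-dimethoxy-4-methylbenzaldehyde | COc1cc(C=O)cc(OC)c1C | starting material
10 | (12-bromododecylidene)triphenylphosphorane | BrCCCCCCCCCCCC=P(c1ccccc1)(c1ccccc1)c1ccccc1 | intermediate (not isolated)
11 | 5-[(1Z)-13-bromotridec-1-en-1-yl]-1,3-dimethoxy-2-methylbenzene | COc1cc(/C=C\CCCCCCCCCCCBr)cc(OC)c1C | intermediate
12 | [(12Z)-13-(3,5-dimethoxy-4-methylphenyl)tridec-12-en-1-yl]triphenylphosphonium bromide | COc1cc(/C=C\CCCCCCCCCCC[P+](c2ccccc2)(c2ccccc2)c2ccccc2)cc(OC)c1C.[Br-] | intermediate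
13 | [(12Z)-13-(3,5-dimethoxy-4-methylphenyl)tridec-12-en-1-ylidene]triphenylphosphorane | COc1cc(/C=C\CCCCCCCCCCC=P(c2ccccc2)(c2ccccc2)c2ccccc2)cc(OC)c1C | intermediate (not isolated)
14 | 1,3-bis(benzyloxy)-5-[(1Z,13Z)-14-(3,5-dimethoxy-4-methylphenyl)tetradeca-1,13-dien-1-yl]-2-methylbenzene | COc1cc(/C=C\CCCCCCCCCC/C=C\c2cc(OCc3ccccc3)c(C)c(OCc3ccccc3)c2)cc(OC)c1C | intermediate
15 | 5-[14-(3,5-dimethoxy-4-methylphenyl)tetradecyl]-2-methylbenzene-1,3-diol | COc1cc(CCCCCCCCCCCCCCc2cc(O)c(C)c(O)c2)cc(OC)c1C | intermediate
16 | 5-[14-(3-hydroxy-5-methoxy-4-methylphenyl)tetradecyl]-2-methylbenzene-1,3-diol | COc1cc(CCCCCCCCCCCCCCc2cc(O)c(C)c(O)c2)cc(O)c1C | intermediate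
17 | hexamethylenetetramine | C1N2CN3CN1CN(C2)C3 | starting material
18 | tetra-aldimine of 19, drawn as the N-unsubstituted imine (in the flask each nitrogen still carries fragments of the opened cage) | COc1c(C)c(O)c(C=N)c(CCCCCCCCCCCCCCc2c(C=N)c(O)c(C)c(O)c2C=N)c1C=N | intermediate (not isolated)
19 | 2-[14-(2,6-diformyl-3,5-dihydroxy-4-methylphenyl)tetradecyl]-6-hydroxy-4-methoxy-5-methylbenzene-1,3-dicarbaldehyde | COc1c(C)c(O)c(C=O)c(CCCCCCCCCCCCCCc2c(C=O)c(O)c(C)c(O)c2C=O)c1C=O | intermediate
20 | tetraformate of 21 (formyloxy groups at the four former formyl positions) | COc1c(C)c(O)c(OC=O)c(CCCCCCCCCCCCCCc2c(OC=O)c(O)c(C)c(O)c2OC=O)c1OC=O | intermediate (not isolated)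
21 | 3-[14-(2,3,5,6-tetrahydroxy-4-methylphenyl)tetradecyl]-5-methoxy-6-methylbenzene-1,2,4-triol | COc1c(C)c(O)c(O)c(CCCCCCCCCCCCCCc2c(O)c(O)c(C)c(O)c2O)c1O | intermediate
22 | 2-[14-(2,5-dihydroxy-4-methyl-3,6-dioxocyclohexa-1,4-dien-1-yl)tetradecyl]-3-hydroxy-6-methoxy-5-methylcyclohexa-2,5-diene-1,4-dione | COC1=C(C)C(=O)C(O)=C(CCCCCCCCCCCCCCC2=C(O)C(=O)C(C)=C(O)C2=O)C1=O | target

Total step count: 12. Longest linear sequence: 9 steps (steps 1–3 and 7–12, or equally steps 4–12).

Steps most likely to fail

Step 11. The peroxide may oxidise the newly formed diol and hydroquinone units, or cleave the rings, before all four formyl groups have rearranged, leaving partially oxidised mixtures. The fallback sets out from 19 and comes back at 21. The three phenols of 19 are capped with benzyl bromide (K2CO3, DMF) to give 4-(benzyloxy)-2-{14-[3,5-bis(benzyloxy)-2,6-diformyl-4-methylphenyl]tetradecyl}-6-methoxy-5-methylbenzene-1,3-dicarbaldehyde F1. Baeyer–Villiger oxidation with mCPBA (CH2Cl2, NaHCO3), in which every formyl group is ortho and para to an alkoxy group, should give the tri-O-benzyl tetraformate F2. Methanolysis (K2CO3, MeOH, Ar) gives the much less oxidisable 4-(benzyloxy)-2-{14-[3,5-bis(benzyloxy)-2,6-dihydroxy-4-methylphenyl]tetradecyl}-6-methoxy-5-methylbenzene-1,3-diol F3. Hydrogenolysis (H2, Pd/C) then returns heptaol 21.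

Step 10. Formylation may stall after one formyl group per ring, because each formyl group deactivates its ring and the remaining site is flanked by the chain. The fallback sets out from 16 and comes back at 19. Exhaustive bromination (NBS, 4 equiv, MeCN, 0 °C) gives 2,4-dibromo-3-[14-(2,6-dibromo-3,5-dihydroxy-4-methylphenyl)tetradecyl]-5-methoxy-6-methylphenol F4. Protection of the three phenols (NaH, MOMCl, DMF) gives the tris(methoxymethyl) ether of the tetrabromide F5. Fourfold bromine–lithium exchange (t-BuLi, THF, −78 °C) with a DMF quench gives the tris(methoxymethyl) ether of the tetra-aldehyde F6. Aqueous HCl in THF removes the acetals and returns 19.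

Step 5. The ylide may be consumed by alkylation at the bromide terminus of a second molecule, or base may eliminate HBr, giving oligomeric phosphonium salts in place of the alkene. The fallback sets out from 9 and comes back at 11. 12-Bromododecan-1-ol F7 is quaternised with triphenylphosphine (7) to (12-hydroxydodecyl)triphenylphosphonium bromide F8. Two equivalents of KN(SiMe3)2 give the alkoxide ylide, which reacts with 9 to give (12Z)-13-(3,5-dimethoxy-4-methylphenyl)tridec-12-en-1-ol F9. Appel bromination (CBr4, PPh3, CH2Cl2) returns bromide 11.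

Further compounds
F1 | step 11 | 4-(benzyloxy)-2-{14-[3,5-bis(benzyloxy)-2,6-diformyl-4-methylphenyl]tetradecyl}-6-methoxy-5-methylbenzene-1,3-dicarbaldehyde | COc1c(C)c(OCc3ccccc3)c(C=O)c(CCCCCCCCCCCCCCc2c(C=O)c(OCc3ccccc3)c(C)c(OCc3ccccc3)c2C=O)c1C=O
F2 | step 11 | 4-(benzyloxy)-2-{14-[3,5-bis(benzyloxy)-2,6-bis(formyloxy)-4-methylphenyl]tetradecyl}-6-methoxy-5-methylbenzene-1,3-diyl diformate | COc1c(C)c(OCc3ccccc3)c(OC=O)c(CCCCCCCCCCCCCCc2c(OC=O)c(OCc3ccccc3)c(C)c(OCc3ccccc3)c2OC=O)c1OC=O
F3 | step 11 | 4-(benzyloxy)-2-{14-[3,5-bis(benzyloxy)-2,6-dihydroxy-4-methylphenyl]tetradecyl}-6-methoxy-5-methylbenzene-1,3-diol | COc1c(C)c(OCc3ccccc3)c(O)c(CCCCCCCCCCCCCCc2c(O)c(OCc3ccccc3)c(C)c(OCc3ccccc3)c2O)c1O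
F4 | step 10 | 2,4-dibromo-3-[14-(2,6-dibromo-3,5-dihydroxy-4-methylphenyl)tetradecyl]-5-methoxy-6-methylphenol | COc1c(C)c(O)c(Br)c(CCCCCCCCCCCCCCc2c(Br)c(O)c(C)c(O)c2Br)c1Br
F5 | step 10 | 1,3-dibromo-2-{14-[2,6-dibromo-3,5-bis(methoxymethoxy)-4-methylphenyl]tetradecyl}-4-methoxy-6-(methoxymethoxy)-5-methylbenzene | COc1c(C)c(OCOC)c(Br)c(CCCCCCCCCCCCCCc2c(Br)c(OCOC)c(C)c(OCOC)c2Br)c1Br
F6 | step 10 | 2-{14-[2,6-diformyl-3,5-bis(methoxymethoxy)-4-methylphenyl]tetradecyl}-4-methoxy-6-(methoxymethoxy)-5-methylbenzene-1,3-dicarbaldehyde | COc1c(C)c(OCOC)c(C=O)c(CCCCCCCCCCCCCCc2c(C=O)c(OCOC)c(C)c(OCOC)c2C=O)c1C=O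
F7 | step 5 | 12-bromododecan-1-ol | OCCCCCCCCCCCCBr
F8 | step 5 | (12-hydroxydodecyl)triphenylphosphonium bromide | OCCCCCCCCCCCC[P+](c1ccccc1)(c1ccccc1)c1ccccc1.[Br-]
F9 | step 5 | (12Z)-13-(3,5-dimethoxy-4-methylphenyl)tridec-12-en-1-ol | COc1cc(/C=C\CCCCCCCCCCCO)cc(OC)c1C
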